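**Plan**

1. Core numbering: C1(OMe)–C2(OAc)–C3(OMe)=C4–C5(allyl)–C6(Me)–C7(aryl), with C8=O bridging C1 and C5. Without C5, the cyclopentanone ring C8–C1–C7–C6–C5 is the four-carbon unit C8–C1–C7–C6: the methoxy-bearing α-carbon C1 is bonded to benzylic C7, and C7–C6 carries the trans aryl/methyl pair of an (E)-propenylarene. That is the adduct of a methoxy-keteniminium ion and the alkene.
2. Retrosynthesis: remove the acetyl group; add MeOH back across C3=C4 (C3 dimethyl ketal); cut C1–C2 (aldol); cut C5–allyl and C5–C4; excise C5 (C8–C5 and C5–C6); last, cut C1–C7 and C6–C8.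
3. Forward: the cyclobutanone ring (C8, C1, C7, C6) is made first and enlarged to the cyclopentanone by insertion of C5 as a β-keto ester carbon. C5 is then made quaternary (2-methoxyallyl, then allyl). The six-membered ring C1–C2–C3–C4–C5–C8 is closed by aldol addition, and only then is the enol ether formed, because the cis C5/C2 geometry at C3=C4 is enforced only by the ring.
4. Stereochemistry: C6/C7 relative from the (E)-alkene, absolute from the C2-symmetric pyrrolidine; C5 from allylation anti to the C6 methyl; C1 from the tether; C2 from the lithium-chelated aldol transition state.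

Key step: step 2

For step 2, whichever hand of the auxiliary favours the cyclobutanone enantiomer drawn is taken; nothing else in the route changes with that choice.

**Route**

Step 1
Reactants: 1 methoxyacetyl chloride; 2 trans-2,5-dimethylpyrrolidine (one enantiomer, chosen to give 7 in step 2)
Product: 3 2-methoxy-1-(trans-2,5-dimethylpyrrolidin-1-yl)ethan-1-one
Conditions: aq. NaOH, CH2Cl2, 0 °C → rt
Reagents that add atoms: none
Why: Schotten–Baumann N-acylation of the secondary amine by the acid chloride is fast at 0 °C and leaves both stereocentres of the C2-symmetric auxiliary untouched.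

Step 2
Reactants: 3 2-methoxy-1-(trans-2,5-dimethylpyrrolidin-1-yl)ethan-1-one; 4 (E)-1,2-dimethoxy-4-(prop-1-en-1-yl)benzene
Product: 7 (2S,3S,4R)-3-(3,4-dimethoxyphenyl)-2-methoxy-4-methylcyclobutan-1-one, via keteniminium triflate 5 (not isolated), via cyclobutaniminium triflate 6 (not isolated)
Conditions: Tf2O, 2,6-di-tert-butylpyridine, ClCH2CH2Cl, −25 °C, then 4, → 40 °C; then aq. NaHCO3, rt
Reagents that add atoms: water, O
Why: O-Triflation of amide 3 and loss of triflic acid to the hindered pyridine should give keteniminium ion 5; its electrophilic central carbon C8 is attacked by the methyl-bearing alkene carbon C6, the charge settles on benzylic C7 (stabilised by the para-methoxy group), and the aminoenol-ether carbon C1 collapses onto C7 to give iminium 6, which bicarbonate hydrolysis turns into ketone 7. The closest known reaction type is the keteniminium–alkene [2+2] cycloaddition of Tf2O-activated tertiary amides, including its auxiliary-controlled form with 2,5-disubstituted pyrrolidines. The four-membered ring closes stepwise, the second bond by polar collapse of C1 onto the benzylic cation (4-exo-trig at C7, formally a thermal [2+2]). C7 and C6 keep the trans relation of the (E)-alkene because the short-lived cation closes to the less crowded arrangement; their absolute configuration is set by the pyrrolidine methyl group that blocks one face of the keteniminium ion (C2 symmetry removes any iminium geometry issue), and C1 forms trans to the aryl group but is erased later through its enolate. The step needs regiocontrol and acid tolerance: the polarity match (nucleophilic C6, cation-stabilising veratryl group at C7) places the aryl group next to C1, and the non-nucleophilic base buffers triflic acid so that the electron-rich propenylarene is not oligomerised.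

Step 3
Reactants: 7 (2S,3S,4R)-3-(3,4-dimethoxyphenyl)-2-methoxy-4-methylcyclobutan-1-one; 8 ethyl diazoacetate
Product: 9 ethyl (3S,4S,5R)-4-(3,4-dimethoxyphenyl)-3-methoxy-5-methyl-2-oxocyclopentane-1-carboxylate
Conditions: BF3·OEt2, CH2Cl2, −40 °C → 0 °C
Reagents that add atoms: none
Why: Büchner–Curtius–Schlotterbeck homologation, in which the BF3-activated strained cyclobutanone adds the diazoacetate carbon and nitrogen leaves with 1,2-shift of C6 rather than C1, because the inductively withdrawing methoxy group lowers the migratory aptitude of C1 as α-heteroatoms generally do in diazoalkane insertions; C6 migrates with retention and the enolisable β-keto ester resists a second insertion.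

Step 4
Reactants: 9 ethyl (3S,4S,5R)-4-(3,4-dimethoxyphenyl)-3-methoxy-5-methyl-2-oxocyclopentane-1-carboxylate; 10 prop-2-en-1-ol
Product: 11 prop-2-en-1-yl (3S,4S,5R)-4-(3,4-dimethoxyphenyl)-3-methoxy-5-methyl-2-oxocyclopentane-1-carboxylate
Conditions: 10 (excess), DMAP (cat.), toluene, reflux, 4 Å sieves
Reagents that add atoms: none
Why: DMAP-catalysed transesterification of an enolisable β-keto ester is driven by removal of ethanol on the sieves, and the two epimerisable centres C1 and C5 are both reset later.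

Step 5
Reactants: 12 2-methoxyprop-1-ene
Product: 13 3-bromo-2-methoxyprop-1-ene
Conditions: NBS, CH2Cl2, −20 °C → rt; distilled
Reagents that add atoms: N-bromosuccinimide, O=C1CCC(=O)N1Br
Why: Electrophilic bromination of the enol ether gives an oxocarbenium ion that loses a methyl proton, an ionic allylic bromination with double-bond transposition that is the usual way to this acetonyl-cation equivalent.

Step 6
Reactants: 11 prop-2-en-1-yl (3S,4S,5R)-4-(3,4-dimethoxyphenyl)-3-methoxy-5-methyl-2-oxocyclopentane-1-carboxylate; 13 3-bromo-2-methoxyprop-1-ene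
Product: 14 prop-2-en-1-yl (3S,4S,5R)-4-(3,4-dimethoxyphenyl)-3-methoxy-1-(2-methoxyprop-2-en-1-yl)-5-methyl-2-oxocyclopentane-1-carboxylate
Conditions: K2CO3, acetone, 50 °C
Reagents that add atoms: none
Why: SN2 C-alkylation of the carbonate-generated β-keto ester enolate by a reactive allylic bromide occurs only at C5, whose configuration does not matter because step 7 passes through the planar enolate again.

Step 7
Reactants: 14 prop-2-en-1-yl (3S,4S,5R)-4-(3,4-dimethoxyphenyl)-3-methoxy-1-(2-methoxyprop-2-en-1-yl)-5-methyl-2-oxocyclopentane-1-carboxylate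
Product: 15 (2R,3R,4S,5S)-4-(3,4-dimethoxyphenyl)-5-methoxy-2-(2-methoxyprop-2-en-1-yl)-3-methyl-2-(prop-2-en-1-yl)cyclopentan-1-one
Conditions: Pd2(dba)3 (2.5 mol %), PPh3 (10 mol %), THF, 25–40 °C
Reagents that add atoms: none
Why: Tsuji decarboxylative allylation, in which zerovalent palladium ionises the allyl ester, CO2 is lost and the C5 enolate recombines with the π-allyl unit at the same carbon, the allyl group entering the enolate face anti to the adjacent C6 methyl group (the trans-disposed C7 aryl group lies pseudo-equatorial and does not shield that face), so that allyl ends up trans and the methoxyallyl arm cis to the methyl group, as the bridge requires.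

Step 8
Reactants: 15 (2R,3R,4S,5S)-4-(3,4-dimethoxyphenyl)-5-methoxy-2-(2-methoxyprop-2-en-1-yl)-3-methyl-2-(prop-2-en-1-yl)cyclopentan-1-one
Product: 17 (2R,3R,4S,5S)-4-(3,4-dimethoxyphenyl)-2-(3-hydroxy-2,2-dimethoxypropyl)-5-methoxy-3-methyl-2-(prop-2-en-1-yl)cyclopentan-1-one, via methoxy-epoxide 16 (not isolated)
Conditions: mCPBA (1.0 equiv), MeOH, −20 °C → 0 °C
Reagents that add atoms: mCPBA, O=C(OO)c1cccc(Cl)c1; methanol, CO
Why: Prilezhaev epoxidation is much faster at the electron-rich 1,1-disubstituted enol ether than at the monosubstituted allyl alkene or in Baeyer–Villiger attack on the ketone, and methanol opens the labile 2-methoxyoxirane at its acetal carbon to the α-hydroxy dimethyl ketal, which masks C3 as a non-enolisable ketone equivalent and creates no stereocentre of consequence.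

Step 9
Reactants: 17 (2R,3R,4S,5S)-4-(3,4-dimethoxyphenyl)-2-(3-hydroxy-2,2-dimethoxypropyl)-5-methoxy-3-methyl-2-(prop-2-en-1-yl)cyclopentan-1-one
Product: 18 3-[(1R,2R,3S,4S)-3-(3,4-dimethoxyphenyl)-4-methoxy-2-methyl-5-oxo-1-(prop-2-en-1-yl)cyclopentyl]-2,2-dimethoxypropanal
Conditions: Dess–Martin periodinane, pyridine, CH2Cl2, 0 °C → rt
Reagents that add atoms: none
Why: Dess–Martin oxidation of the primary alcohol under pyridine buffering stops at the aldehyde and spares the ketal, the ketone and the alkene, and the aldehyde carries no α-hydrogen and therefore cannot enolise or epimerise.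

Step 10
Reactants: 18 3-[(1R,2R,3S,4S)-3-(3,4-dimethoxyphenyl)-4-methoxy-2-methyl-5-oxo-1-(prop-2-en-1-yl)cyclopentyl]-2,2-dimethoxypropanal
Product: 19 (1S,2R,5R,6R,7S)-7-(3,4-dimethoxyphenyl)-2-hydroxy-1,3,3-trimethoxy-6-methyl-5-(prop-2-en-1-yl)bicyclo[3.2.1]octan-8-one
Conditions: LiN(SiMe3)2, THF, −78 °C → −40 °C; AcOH quench
Reagents that add atoms: none
Why: Intramolecular lithium aldol addition (6-enolendo-exo-trig), in which the C8 ketone can enolise only toward C1 because C5 is quaternary and the aldehyde cannot enolise at all, the arm on C5 reaches C1 only on its own ring face, which fixes C1, and the lithium-bridged closed (Zimmerman–Traxler-type) transition state holds the aldehyde oxygen gauche to C8, which sets the C2 hydroxyl syn to the C8 carbonyl.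

Step 11
Reactants: 19 (1S,2R,5R,6R,7S)-7-(3,4-dimethoxyphenyl)-2-hydroxy-1,3,3-trimethoxy-6-methyl-5-(prop-2-en-1-yl)bicyclo[3.2.1]octan-8-one
Product: 22 (1S,2S,5S,6R,7S)-7-(3,4-dimethoxyphenyl)-2-hydroxy-1,3-dimethoxy-6-methyl-5-(prop-2-en-1-yl)bicyclo[3.2.1]oct-3-en-8-one (core numbering), via silyl ether ketal 20 (not isolated), via silylated enol ether 21 (not isolated)
Conditions: Me3SiOTf (2.5 equiv), iPr2NEt (3 equiv), CH2Cl2, −20 °C → rt; then Bu4NF/AcOH, THF, 0 °C
Reagents that add atoms: none
Why: Silyl-triflate-mediated ketal-to-enol-ether elimination, in which Me3SiOTf first silylates the C2 hydroxyl (blocking retro-aldol cleavage), then ionises the C3 ketal to an oxocarbenium ion from which the hindered amine removes a C4 methylene proton in preference to the single C2 methine proton shielded by the silyloxy group and the quaternary C1, the ring enforcing the cis C5/C2 geometry of the enol ether, and buffered fluoride finally frees the alcohol without strong base.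

Step 12
Reactants: 22 (1S,2S,5S,6R,7S)-7-(3,4-dimethoxyphenyl)-2-hydroxy-1,3-dimethoxy-6-methyl-5-(prop-2-en-1-yl)bicyclo[3.2.1]oct-3-en-8-one
Product: 23 (1S,2S,5S,6R,7S)-7-(3,4-dimethoxyphenyl)-1,3-dimethoxy-6-methyl-8-oxo-5-(prop-2-en-1-yl)bicyclo[3.2.1]oct-3-en-2-yl acetate (core numbering; CNP0221003.1)
Conditions: Ac2O, pyridine, DMAP (cat.), CH2Cl2, 0 °C → rt
Reagents that add atoms: acetic anhydride, CC(=O)OC(C)=O
Why: DMAP-catalysed acetylation of the secondary alcohol proceeds under mildly basic conditions that leave the enol ether, the ketone and all five stereocentres unchanged.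

**Compound list**

1 | methoxyacetyl chloride | COCC(Cl)=O | starting material
2 | trans-2,5-dimethylpyrrolidine (one enantiomer; the structures of 2, 3, 5, 6, F5 and F6 do not show the hand of the auxiliary) | CC1CCC(C)N1 | starting material
3 | 2-methoxy-1-(trans-2,5-dimethylpyrrolidin-1-yl)ethan-1-one | COCC(=O)N1C(C)CCC1C | intermediate
4 | (E)-1,2-dimethoxy-4-(prop-1-en-1-yl)benzene | C/C=C/c1ccc(OC)c(OC)c1 | starting material
5 | 1-(2-methoxyethenylidene)-trans-2,5-dimethylpyrrolidinium triflate (keteniminium salt) | COC=C=[N+]1C(C)CCC1C.[O-]S(=O)(=O)C(F)(F)F | intermediate (not isolated)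
6 | 1-[(2S,3S,4R)-3-(3,4-dimethoxyphenyl)-2-methoxy-4-methylcyclobutylidene]-trans-2,5-dimethylpyrrolidinium triflate | [N+]1(=C2[C@@H](OC)[C@H](c3ccc(OC)c(OC)c3)[C@H]2C)C(C)CCC1C.[O-]S(=O)(=O)C(F)(F)F | intermediate (not isolated)
7 | (2S,3S,4R)-3-(3,4-dimethoxyphenyl)-2-methoxy-4-methylcyclobutan-1-one (all-trans) | O=C1[C@@H](OC)[C@H](c2ccc(OC)c(OC)c2)[C@H]1C | intermediate
8 | ethyl diazoacetate | CCOC(=O)C=[N+]=[N-] | starting material
9 | ethyl (3S,4S,5R)-4-(3,4-dimethoxyphenyl)-3-methoxy-5-methyl-2-oxocyclopentane-1-carboxylate (C5 epimers and enol; aryl trans to methyl) | O=C1[C@@H](OC)[C@H](c2ccc(OC)c(OC)c2)[C@@H](C)C1C(=O)OCC | intermediate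
10 | prop-2-en-1-ol (allyl alcohol) | C=CCO | starting material
11 | prop-2-en-1-yl (3S,4S,5R)-4-(3,4-dimethoxyphenyl)-3-methoxy-5-methyl-2-oxocyclopentane-1-carboxylate (C5 epimers and enol) | O=C1[C@@H](OC)[C@H](c2ccc(OC)c(OC)c2)[C@@H](C)C1C(=O)OCC=C | intermediate
12 | 2-methoxyprop-1-ene | C=C(C)OC | starting material
13 | 3-bromo-2-methoxyprop-1-ene (2-methoxyallyl bromide) | C=C(OC)CBr | intermediate
14 | prop-2-en-1-yl (3S,4S,5R)-4-(3,4-dimethoxyphenyl)-3-methoxy-1-(2-methoxyprop-2-en-1-yl)-5-methyl-2-oxocyclopentane-1-carboxylate (C5 epimers) | O=C1[C@@H](OC)[C@H](c2ccc(OC)c(OC)c2)[C@@H](C)C1(CC(OC)=C)C(=O)OCC=C | intermediate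
15 | (2R,3R,4S,5S)-4-(3,4-dimethoxyphenyl)-5-methoxy-2-(2-methoxyprop-2-en-1-yl)-3-methyl-2-(prop-2-en-1-yl)cyclopentan-1-one (allyl trans to methyl, methyl trans to aryl) | O=C1[C@@H](OC)[C@H](c2ccc(OC)c(OC)c2)[C@@H](C)[C@@]1(CC=C)CC(OC)=C | intermediate
16 | (2R,3R,4S,5S)-4-(3,4-dimethoxyphenyl)-5-methoxy-2-[(2-methoxyoxiran-2-yl)methyl]-3-methyl-2-(prop-2-en-1-yl)cyclopentan-1-one (epoxide epimers) | O=C1[C@@H](OC)[C@H](c2ccc(OC)c(OC)c2)[C@@H](C)[C@@]1(CC=C)CC2(OC)CO2 | intermediate (not isolated)
17 | (2R,3R,4S,5S)-4-(3,4-dimethoxyphenyl)-2-(3-hydroxy-2,2-dimethoxypropyl)-5-methoxy-3-methyl-2-(prop-2-en-1-yl)cyclopentan-1-one | O=C1[C@@H](OC)[C@H](c2ccc(OC)c(OC)c2)[C@@H](C)[C@@]1(CC=C)CC(OC)(OC)CO | intermediate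
18 | 3-[(1R,2R,3S,4S)-3-(3,4-dimethoxyphenyl)-4-methoxy-2-methyl-5-oxo-1-(prop-2-en-1-yl)cyclopentyl]-2,2-dimethoxypropanal | O=C1[C@@H](OC)[C@H](c2ccc(OC)c(OC)c2)[C@@H](C)[C@@]1(CC=C)CC(OC)(OC)C=O | intermediate
19 | (1S,2R,5R,6R,7S)-7-(3,4-dimethoxyphenyl)-2-hydroxy-1,3,3-trimethoxy-6-methyl-5-(prop-2-en-1-yl)bicyclo[3.2.1]octan-8-one (hydroxyl syn to C8=O) | C=CC[C@]12CC(OC)(OC)[C@H](O)[C@](OC)(C1=O)[C@H](c1ccc(OC)c(OC)c1)[C@H]2C | intermediate
20 | (1S,2R,5R,6R,7S)-7-(3,4-dimethoxyphenyl)-1,3,3-trimethoxy-6-methyl-5-(prop-2-en-1-yl)-2-[(trimethylsilyl)oxy]bicyclo[3.2.1]octan-8-one | C=CC[C@]12CC(OC)(OC)[C@H](O[Si](C)(C)C)[C@](OC)(C1=O)[C@H](c1ccc(OC)c(OC)c1)[C@H]2C | intermediate (not isolated)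
21 | (1S,2S,5S,6R,7S)-7-(3,4-dimethoxyphenyl)-1,3-dimethoxy-6-methyl-5-(prop-2-en-1-yl)-2-[(trimethylsilyl)oxy]bicyclo[3.2.1]oct-3-en-8-one (core numbering) | C=CC[C@]12C=C(OC)[C@H](O[Si](C)(C)C)[C@](OC)(C1=O)[C@H](c1ccc(OC)c(OC)c1)[C@H]2C | intermediate (not isolated)
22 | (1S,2S,5S,6R,7S)-7-(3,4-dimethoxyphenyl)-2-hydroxy-1,3-dimethoxy-6-methyl-5-(prop-2-en-1-yl)bicyclo[3.2.1]oct-3-en-8-one (core numbering) | C=CC[C@]12C=C(OC)[C@H](O)[C@](OC)(C1=O)[C@H](c1ccc(OC)c(OC)c1)[C@H]2C | intermediate
23 | (1S,2S,5S,6R,7S)-7-(3,4-dimethoxyphenyl)-1,3-dimethoxy-6-methyl-8-oxo-5-(prop-2-en-1-yl)bicyclo[3.2.1]oct-3-en-2-yl acetate (core numbering) | C=CC[C@]12C=C(OC)[C@H](OC(C)=O)[C@](OC)(C1=O)[C@H](c1ccc(OC)c(OC)c1)[C@H]2C | target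

**Step count and risks**

Total step count: 12. Longest linear sequence: 11 steps (steps 1–4 and 6–12, from methoxyacetyl chloride); step 5 is a one-step side branch.

Step 3. What may go wrong: the migration may lose its bias, with the methoxy-bearing carbon C1 shifting in competition with C6. Alternatively the BF3-bound donor–acceptor cyclobutanone may ionise at the C1–C7 bond and scramble or fragment. The fallback separates carbon–carbon bond formation from the migration and removes the Lewis acid. Setting out from 7, ethyl lithiodiazoacetate (from 8 and LiN(iPr)2, THF, −78 °C; AcOH quench) adds to the C8 carbonyl to give ethyl 2-diazo-2-[(2S,3S,4R)-3-(3,4-dimethoxyphenyl)-1-hydroxy-2-methoxy-4-methylcyclobutyl]acetate F1. Rh2(OAc)4 (1 mol %, CH2Cl2, rt) then converts F1 through its dirhodium carbene by 1,2-shift of the more electron-rich ring carbon C6 with loss of nitrogen, and the route is rejoined at 9.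

Step 11. What may go wrong: proton loss from the C3 oxocarbenium ion may occur at C2 as well as at C4, or the cation may be captured by the allyl alkene (Prins-type closure) before the amine acts. The fallback builds the enol ether by kinetic enolate O-methylation, where regiochemistry rests on the known reluctance of α-silyloxy ketones to deprotonate on the oxygenated side. Setting out from 19, Me3CSiMe2OTf and 2,6-lutidine give (1S,2R,5R,6R,7S)-2-[(tert-butyldimethylsilyl)oxy]-7-(3,4-dimethoxyphenyl)-1,3,3-trimethoxy-6-methyl-5-(prop-2-en-1-yl)bicyclo[3.2.1]octan-8-one F2. Mild acid hydrolysis of the ketal (pyridinium tosylate, wet acetone, 50 °C) gives (1S,2R,5R,6R,7S)-2-[(tert-butyldimethylsilyl)oxy]-7-(3,4-dimethoxyphenyl)-1-methoxy-6-methyl-5-(prop-2-en-1-yl)bicyclo[3.2.1]octane-3,8-dione F3. KN(SiMe3)2 (THF, −78 °C) removes a C4 proton, and methyl triflate with DMPU alkylates the potassium enolate on oxygen (C-alkylation at the neopentyl-like C4 being disfavoured). This gives (1S,2S,5S,6R,7S)-2-[(tert-butyldimethylsilyl)oxy]-7-(3,4-dimethoxyphenyl)-1,3-dimethoxy-6-methyl-5-(prop-2-en-1-yl)bicyclo[3.2.1]oct-3-en-8-one F4. Bu4NF/AcOH removes the silyl group and the route is rejoined at 22.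

Step 2. What may go wrong: triflic anhydride or triflic acid may oligomerise or sulfonylate the electron-rich propenylarene faster than the α-methoxy amide is converted into its keteniminium ion, and facial discrimination may erode at the temperature then needed. The fallback generates the keteniminium ion without Brønsted acid and before the alkene is present. Setting out from 3, oxalyl chloride (CH2Cl2, 0 °C) gives 1-(1-chloro-2-methoxyethylidene)-trans-2,5-dimethylpyrrolidinium chloride F5, which is not isolated. Et3N converts it into the α-chloroenamine 1-(1-chloro-2-methoxyethenyl)-trans-2,5-dimethylpyrrolidine F6. AgOTf (CH2Cl2, −60 °C) abstracts chloride to give keteniminium triflate 5, alkene 4 is added cold, and the route continues through 6 to 7 as in step 2.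

**Further compounds**

F1 | step 3 | ethyl 2-diazo-2-[(2S,3S,4R)-3-(3,4-dimethoxyphenyl)-1-hydroxy-2-methoxy-4-methylcyclobutyl]acetate | CCOC(=O)C(=[N+]=[N-])C1(O)[C@@H](OC)[C@H](c2ccc(OC)c(OC)c2)[C@H]1C
F2 | step 11 | (1S,2R,5R,6R,7S)-2-[(tert-butyldimethylsilyl)oxy]-7-(3,4-dimethoxyphenyl)-1,3,3-trimethoxy-6-methyl-5-(prop-2-en-1-yl)bicyclo[3.2.1]octan-8-one | C=CC[C@]12CC(OC)(OC)[C@H](O[Si](C)(C)C(C)(C)C)[C@](OC)(C1=O)[C@H](c1ccc(OC)c(OC)c1)[C@H]2C
F3 | step 11 | (1S,2R,5R,6R,7S)-2-[(tert-butyldimethylsilyl)oxy]-7-(3,4-dimethoxyphenyl)-1-methoxy-6-methyl-5-(prop-2-en-1-yl)bicyclo[3.2.1]octane-3,8-dione | C=CC[C@]12CC(=O)[C@H](O[Si](C)(C)C(C)(C)C)[C@](OC)(C1=O)[C@H](c1ccc(OC)c(OC)c1)[C@H]2C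
F4 | step 11 | (1S,2S,5S,6R,7S)-2-[(tert-butyldimethylsilyl)oxy]-7-(3,4-dimethoxyphenyl)-1,3-dimethoxy-6-methyl-5-(prop-2-en-1-yl)bicyclo[3.2.1]oct-3-en-8-one | C=CC[C@]12C=C(OC)[C@H](O[Si](C)(C)C(C)(C)C)[C@](OC)(C1=O)[C@H](c1ccc(OC)c(OC)c1)[C@H]2C
F5 | step 2 | 1-(1-chloro-2-methoxyethylidene)-trans-2,5-dimethylpyrrolidinium chloride | COCC(Cl)=[N+]1C(C)CCC1C.[Cl-]
F6 | step 2 | 1-(1-chloro-2-methoxyethenyl)-trans-2,5-dimethylpyrrolidine | COC=C(Cl)N1C(C)CCC1C
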